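**Plan**
Retrosynthesis: cut C13=C14 (Horner–Wadsworth–Emmons) and C5=C6 (Wittig); trade the C11–O and C9–O bonds for C11–C6 and C9–acetyl bonds (double Baeyer–Villiger); then cut C8–C9 and C10–C11 together (Diels–Alder).
Enabling feature: on the carbocycle C8–C9–C10–C11–C12 the chain carbon C7 on C8 and the oxygen on C11 are cis-1,3, so C7–C6 can be tied back to C11 as a helper two-carbon bridge. The carbocycle is then one five-membered ring of a bicyclo[2.2.1]heptan-2-one (C12 the one-carbon bridge, C6 the ketone), the adduct of a 2-silyloxycyclopentadiene with methyl vinyl ketone (C9–C10).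
Forward: chiral cyclopentenone, silyloxy diene, cycloaddition (carbocycle formed inside the bicycle), peracid (helper bond C6–C11 cut, acetyl turned into the C9 oxygen), lactol, upper chain by Wittig, C13 aldehyde, lower chain by Horner–Wadsworth–Emmons.
Stereochemistry: C12 comes from the enzymatically made monoacetate (Pd, retention) and steers the diene face (C8, C11); the endo rule sets C9; both oxygen insertions go with retention; C12 itself comes out cis in the cycloaddition and is reset to trans,trans by equilibrating the C13 aldehyde; 5Z from the Wittig, 13E from the olefination.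

Key step: step 5

Remark: prostaglandin numbering (C1–C20) is used for the carbons of every intermediate; alpha is the ring face that carries the two hydroxyls of the target.
Remark: both enantiomers of cis-4-acetoxycyclopent-2-en-1-ol are taken to be commercial; the (1S,4R) one is used.

Step 1
Reactants: 1 (1S,4R)-cis-4-acetoxycyclopent-2-en-1-ol; 2 nitromethane
Product: 3 (1S,4R)-4-(nitromethyl)cyclopent-2-en-1-ol
Conditions: Pd(PPh3)4 (5 mol %), PPh3, CH3NO2/THF, 50 °C
Reagents that add atoms: none
Why: Tsuji–Trost allylic alkylation, in which ionisation anti to palladium and attack of the nitronate anti to the metal should give net retention, so the nitromethyl group enters cis to the hydroxyl at the carbon remote from it and fixes the future C12.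

Step 2
Reactants: 3 (1S,4R)-4-(nitromethyl)cyclopent-2-en-1-ol
Product: 5 (1S,4R)-4-(dimethoxymethyl)cyclopent-2-en-1-ol, via sodium nitronate 4 (not isolated)
Conditions: NaOMe, MeOH, 0 °C; then added to H2SO4/MeOH, −40 °C
Reagents that add atoms: methanol, CO
Why: Nef reaction in its acetal-forming variant, in which the nitronate is solvolysed in cold acidic methanol straight to the dimethyl acetal, so the beta,gamma-unsaturated aldehyde is never free and C12 should not enolise.

Step 3
Reactants: 5 (1S,4R)-4-(dimethoxymethyl)cyclopent-2-en-1-ol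
Product: 6 (R)-4-(dimethoxymethyl)cyclopent-2-en-1-one
Conditions: MnO2 (10 equiv), CH2Cl2, rt
Reagents that add atoms: none
Why: Allylic oxidation with MnO2 is neutral and selective for the allylic alcohol, so the acetal and the gamma stereocentre C12 should be left alone.

Step 4
Reactants: 6 (R)-4-(dimethoxymethyl)cyclopent-2-en-1-one
Product: 7 (S)-2-(tert-butyldimethylsilyloxy)-5-(dimethoxymethyl)cyclopenta-1,3-diene
Conditions: LDA, THF, −78 °C; TBSCl, DMPU, −78 → −20 °C; cold pentane work-up, used at once
Reagents that add atoms: tert-butyldimethylsilyl chloride, CC(C)(C)[Si](C)(C)Cl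
Why: Kinetic deprotonation at the alpha-prime methylene (C11) and O-silylation (silyl dienol ether formation) should give the cross-conjugated 2-silyloxy diene without removing the gamma hydrogen at C12.

Step 5
Reactants: 7 (S)-2-(tert-butyldimethylsilyloxy)-5-(dimethoxymethyl)cyclopenta-1,3-diene; 8 methyl vinyl ketone
Product: 10 5-endo-acetyl-7-(dimethoxymethyl)bicyclo[2.2.1]heptan-2-one (acetal syn to the carbonyl bridge), via silyl enol ether cycloadduct 9 (not isolated)
Conditions: 8 (5 equiv), toluene, −20 → 0 °C; evaporate; then TBAF, AcOH, THF, 0 °C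
Reagents that add atoms: none
Why: The step is a concerted, asynchronous normal-demand [4+2] cycloaddition (Diels–Alder reaction) between the s-cis-locked silyloxy diene C11=C6(OSi)–C7=C8 and the enone C9=C10, in which the terminus C11, which carries the largest HOMO coefficient next to the silyloxy carbon, bonds to the beta carbon C10 and C8 bonds to the acetyl-bearing C9. The closest known reaction type is the addition of 2-silyloxycyclopenta-1,3-dienes to vinyl ketones and acrylates, which gives 5-acylnorbornan-2-ones after desilylation. Two rings close at once in a suprafacial 4π+2π mode: the carbocycle C8–C9–C10–C11–C12 of the target and the six-membered ring C6–C7–C8–C9–C10–C11, which share the new bonds and make up the bicyclo[2.2.1]heptene. C8 and C11 are set by the diene face that is attacked, which should be the one anti to the dimethoxymethyl group on C12, and C9 by the endo rule, which places the acetyl group on the side of the C6–C7 bridge; C12 is not touched and so ends with its acetal cis to C7 and C6, an arrangement that step 11 corrects. The step needs facial, regio- and endo selectivity and has to outrun the 1,5-hydrogen shift of the diene; the C12 substituent, the silyloxy group, secondary orbital overlap at low temperature and the excess of dienophile should secure these in turn. Buffered fluoride then unmasks the ring ketone without exposing the epimerisable C9 centre to free base.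

Step 6
Reactants: 10 5-endo-acetyl-7-(dimethoxymethyl)bicyclo[2.2.1]heptan-2-one
Product: 11 6-endo-acetoxy-8-(dimethoxymethyl)-2-oxabicyclo[3.2.1]octan-3-one
Conditions: mCPBA (5 equiv), Na2HPO4, CH2Cl2, 0 → 35 °C
Reagents that add atoms: 3-chloroperoxybenzoic acid, OOC(=O)c1cccc(Cl)c1
Why: Double Baeyer–Villiger oxidation, in which the bridgehead C11 should migrate in the strained ring ketone and the secondary C9 in the methyl ketone, both with retention, so the helper bond C6–C11 and the C9–acetyl bond become the 11- and 9-oxygen functions on the alpha face.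

Step 7
Reactants: 11 6-endo-acetoxy-8-(dimethoxymethyl)-2-oxabicyclo[3.2.1]octan-3-one
Product: 12 8-(dimethoxymethyl)-2-oxabicyclo[3.2.1]octane-3,6-diol (lactol, in equilibrium with the open hydroxy aldehyde)
Conditions: DIBAL-H (3.5 equiv), CH2Cl2, −78 °C; MeOH, then aq. potassium sodium tartrate
Reagents that add atoms: none
Why: DIBAL-H at low temperature should stop the lactone at the lactol stage and cleave the acetate, while the acetal is inert and no stereocentre is touched.

Step 8
Reactants: 12 lactol; 13 (4-carboxybutyl)triphenylphosphonium bromide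
Product: 14 (5Z)-7-[2-(dimethoxymethyl)-3,5-dihydroxycyclopentyl]hept-5-enoic acid (all four ring substituents cis: 9alpha,11alpha-diol and 12-epi)
Conditions: 13 (4 equiv), KOtBu (8 equiv), THF, 0 °C; then 12, 0 °C → rt; aq. citric acid
Reagents that add atoms: none
Why: Wittig reaction of the lactol through its open aldehyde with the unstabilised carboxylate ylide should give the 5Z alkene, the usual way of attaching the upper prostaglandin chain, with the excess base only deprotonating the hydroxyls.

Step 9
Reactants: 14 diol acid
Product: 16 (5Z)-7-[3,5-bis(tert-butyldimethylsilyloxy)-2-(dimethoxymethyl)cyclopentyl]hept-5-enoic acid (all-cis), via silyl ester 15 (not isolated)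
Conditions: TBSCl (5 equiv), imidazole, DMAP, DMF, 40 °C; then K2CO3, MeOH/THF/H2O, rt; work-up at pH 5
Reagents that add atoms: tert-butyldimethylsilyl chloride, CC(C)(C)[Si](C)(C)Cl
Why: Silylation of both secondary hydroxyls and, transiently, of the acid, followed by mild basic cleavage of the labile silyl ester, should give the bis-silyl ether that protects the diol during unmasking and olefination.

Step 10
Reactants: 16 bis-silyl ether acetal
Product: 17 (5Z)-7-[3,5-bis(tert-butyldimethylsilyloxy)-2-formylcyclopentyl]hept-5-enoic acid (all-cis, 12-epi aldehyde)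
Conditions: PPTS (0.2 equiv), acetone/H2O (10:1), 50 °C
Reagents that add atoms: water, O
Why: Mild acid-catalysed acetal hydrolysis should free the C13 aldehyde while the secondary silyl ethers, the Z alkene and the acid survive; C12 is still cis at this point.

Step 11
Reactants: 17 12-epi aldehyde; 18 dimethyl (2-oxoheptyl)phosphonate
Product: 20 15-keto-PGF2alpha 9,11-bis(tert-butyldimethylsilyl) ether, via trans aldehyde 19 (not isolated)
Conditions: LiCl (4 equiv), DBU (3.5 equiv), MeCN, rt, 3 h; then 18 (1.5 equiv), 0 °C → rt
Reagents that add atoms: none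
Why: Epimerisation through the aldehyde enolate should move the formyl group from the all-cis array to the thermodynamically favoured position trans to both neighbours, which sets C12, and the Horner–Wadsworth–Emmons reaction in its LiCl/amine variant should then give the 13E enone.

Step 12
Reactants: 20 bis-silyl ether
Product: 21 15-keto-PGF2alpha
Conditions: HF·pyridine, pyridine/THF, 0 °C → rt
Reagents that add atoms: none
Why: Fluoride-mediated desilylation under buffered conditions should free both hydroxyls without touching the enone, the Z alkene or any stereocentre.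

**Compound list**
1 | (1S,4R)-cis-4-acetoxycyclopent-2-en-1-ol | CC(=O)O[C@H]1C=C[C@@H](O)C1 | starting material
2 | nitromethane | C[N+](=O)[O-] | starting material
3 | (1S,4R)-4-(nitromethyl)cyclopent-2-en-1-ol | O=[N+]([O-])C[C@H]1C=C[C@@H](O)C1 | intermediate
4 | sodium nitronate of 3 | [Na+].[O-][N+]([O-])=C[C@H]1C=C[C@@H](O)C1 | intermediate (not isolated)
5 | (1S,4R)-4-(dimethoxymethyl)cyclopent-2-en-1-ol | COC(OC)[C@H]1C=C[C@@H](O)C1 | intermediate
6 | (R)-4-(dimethoxymethyl)cyclopent-2-en-1-one | COC(OC)[C@H]1C=CC(=O)C1 | intermediate
7 | (S)-2-(tert-butyldimethylsilyloxy)-5-(dimethoxymethyl)cyclopenta-1,3-diene | COC(OC)[C@H]1C=CC(O[Si](C)(C)C(C)(C)C)=C1 | intermediate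
8 | methyl vinyl ketone (but-3-en-2-one) | CC(=O)C=C | starting material
9 | 1-[7-(dimethoxymethyl)-5-(tert-butyldimethylsilyloxy)bicyclo[2.2.1]hept-5-en-2-yl]ethanone, 2-endo acetyl, acetal syn to the enol ether bridge | COC(OC)[C@H]1[C@@H](C=C2O[Si](C)(C)C(C)(C)C)[C@@H](C(C)=O)C[C@H]12 | intermediate (not isolated)
10 | 5-endo-acetyl-7-(dimethoxymethyl)bicyclo[2.2.1]heptan-2-one, acetal syn to the carbonyl bridge | COC(OC)[C@H]1[C@@H](CC2=O)[C@@H](C(C)=O)C[C@H]12 | intermediate
11 | 6-endo-acetoxy-8-(dimethoxymethyl)-2-oxabicyclo[3.2.1]octan-3-one, acetal over the lactone bridge | COC(OC)[C@H]1[C@@H](CC(=O)O2)[C@@H](OC(C)=O)C[C@H]12 | intermediate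
12 | 8-(dimethoxymethyl)-2-oxabicyclo[3.2.1]octane-3,6-diol (bridged lactol, 6-endo hydroxyl, anomers) | COC(OC)[C@H]1[C@@H](CC(O)O2)[C@@H](O)C[C@H]12 | intermediate
13 | (4-carboxybutyl)triphenylphosphonium bromide | [Br-].OC(=O)CCCC[P+](c1ccccc1)(c1ccccc1)c1ccccc1 | starting material
14 | (5Z)-7-[2-(dimethoxymethyl)-3,5-dihydroxycyclopentyl]hept-5-enoic acid, all-cis ring (8alpha chain, 9alpha-OH, 11alpha-OH, 12alpha acetal) | COC(OC)[C@H]1[C@@H](C/C=C\CCCC(=O)O)[C@@H](O)C[C@H]1O | intermediate
15 | tert-butyldimethylsilyl ester of 16 | COC(OC)[C@H]1[C@@H](C/C=C\CCCC(=O)O[Si](C)(C)C(C)(C)C)[C@@H](O[Si](C)(C)C(C)(C)C)C[C@H]1O[Si](C)(C)C(C)(C)C | intermediate (not isolated)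
16 | (5Z)-7-[3,5-bis(tert-butyldimethylsilyloxy)-2-(dimethoxymethyl)cyclopentyl]hept-5-enoic acid, all-cis ring | COC(OC)[C@H]1[C@@H](C/C=C\CCCC(=O)O)[C@@H](O[Si](C)(C)C(C)(C)C)C[C@H]1O[Si](C)(C)C(C)(C)C | intermediate
17 | (5Z)-7-[3,5-bis(tert-butyldimethylsilyloxy)-2-formylcyclopentyl]hept-5-enoic acid, all-cis ring (12-epi aldehyde) | O=C[C@H]1[C@@H](C/C=C\CCCC(=O)O)[C@@H](O[Si](C)(C)C(C)(C)C)C[C@H]1O[Si](C)(C)C(C)(C)C | intermediate
18 | dimethyl (2-oxoheptyl)phosphonate | CCCCCC(=O)CP(=O)(OC)OC | starting material
19 | C12 epimer of 17 (formyl beta, trans to both ring neighbours) | O=C[C@@H]1[C@@H](C/C=C\CCCC(=O)O)[C@@H](O[Si](C)(C)C(C)(C)C)C[C@H]1O[Si](C)(C)C(C)(C)C | intermediate (not isolated)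
20 | 15-keto-PGF2alpha 9,11-bis(tert-butyldimethylsilyl) ether | CCCCCC(=O)/C=C/[C@@H]1[C@@H](C/C=C\CCCC(=O)O)[C@@H](O[Si](C)(C)C(C)(C)C)C[C@H]1O[Si](C)(C)C(C)(C)C | intermediate
21 | 15-keto-PGF2alpha, (5Z,13E)-9alpha,11alpha-dihydroxy-15-oxoprosta-5,13-dien-1-oic acid | CCCCCC(=O)/C=C/[C@@H]1[C@@H](C/C=C\CCCC(=O)O)[C@@H](O)C[C@H]1O | target

**Step count and risks**
Total steps: 12. Longest linear sequence: 12 steps (1 to 21).

Step 5. What may go wrong: erosion of endo selectivity in the uncatalysed addition of the vinyl ketone, and loss of diene 7 through 1,5-hydrogen shift or dimerisation before it is trapped. Fallback: the fallback sets out from 7, which is combined with but-3-yn-2-one, a faster dienophile for which no endo/exo question arises, to give 1-[7-(dimethoxymethyl)-5-(tert-butyldimethylsilyloxy)bicyclo[2.2.1]hepta-2,5-dien-2-yl]ethanone F1. Conjugate reduction of its enone with [(Ph3P)CuH]6 in wet toluene should deliver hydride to C10 and protonate the copper enolate at C9 from the open exo face, which puts the acetyl group endo. The fallback comes back to the route at 9, which is desilylated to 10 as in step 5.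

Step 6. What may go wrong: slow oxygen insertion at the unstrained methyl ketone, so that long exposure to peracid degrades the acetal; methylene rather than bridgehead migration at the hindered ring ketone is a second concern that this fallback does not remove. Fallback: the fallback sets out from 10, which with one equivalent of mCPBA at 0 °C should react only at the strained ring ketone to give the keto lactone F2. TMSCl, NaI and Et3N in MeCN convert the methyl ketone into the more substituted silyl enol ether F3. Ozonolysis (O3, then Me2S) cuts this to the C9 ketone F4. NaBH4 at −40 °C should add hydride from the exo face to give the 9alpha-hydroxy lactone F5, and DIBAL-H reduces this to lactol 12, where the fallback comes back to the route.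

Step 11. What may go wrong: beta-elimination of the C11 silyloxy group from the aldehyde enolate in competition with epimerisation, or olefination before epimerisation is complete. Fallback: the fallback sets out from 14 and leaves the silyl groups out. Aqueous acid (AcOH/THF/H2O) hydrolyses the acetal of 14 to the hydroxy aldehyde, which with its cis 9-hydroxyl should rest as the bridged lactol (5Z)-7-(3,5-dihydroxy-2-oxabicyclo[2.2.1]heptan-7-yl)hept-5-enoic acid F6. Under LiCl/DBU with 18, only the epimerised trans aldehyde, which cannot close to a lactol, is free to be olefinated, and hydroxide at C11 is a poorer leaving group than silanolate. The fallback comes back to the route at the target 21.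

**Further compounds**
F1 | step 5 | 1-[7-(dimethoxymethyl)-5-(tert-butyldimethylsilyloxy)bicyclo[2.2.1]hepta-2,5-dien-2-yl]ethanone | COC(OC)[C@H]1[C@@H](C=C2O[Si](C)(C)C(C)(C)C)C(C(C)=O)=C[C@H]12
F2 | step 6 | 6-endo-acetyl-8-(dimethoxymethyl)-2-oxabicyclo[3.2.1]octan-3-one | COC(OC)[C@H]1[C@@H](CC(=O)O2)[C@@H](C(C)=O)C[C@H]12
F3 | step 6 | 8-(dimethoxymethyl)-6-[1-(trimethylsilyloxy)ethylidene]-2-oxabicyclo[3.2.1]octan-3-one | COC(OC)[C@H]1[C@@H](CC(=O)O2)C(=C(C)O[Si](C)(C)C)C[C@H]12
F4 | step 6 | 8-(dimethoxymethyl)-2-oxabicyclo[3.2.1]octane-3,6-dione | COC(OC)[C@H]1[C@@H](CC(=O)O2)C(=O)C[C@H]12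
F5 | step 6 | 6-endo-hydroxy-8-(dimethoxymethyl)-2-oxabicyclo[3.2.1]octan-3-one | COC(OC)[C@H]1[C@@H](CC(=O)O2)[C@@H](O)C[C@H]12
F6 | step 11 | (5Z)-7-(3,5-dihydroxy-2-oxabicyclo[2.2.1]heptan-7-yl)hept-5-enoic acid | OC2[C@H]1[C@@H](C/C=C\CCCC(=O)O)[C@@H](O2)C[C@H]1O
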